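The dihydropyranone ring C is taken apart in a [3+3] sense at O1–C2 and C4–C4a. This leaves a 2,4-diprenylresorcinol (ring A) and a 3,4-dimethoxycinnamoyl unit (C2–C3–C4 plus ring B). The two halves are first joined through O1 as an o-iodoaryl cinnamate. In one flask, iodine–lithium exchange at C4a shifts the acyl group from O1 to C4a (anionic Fries rearrangement). The freed O1–H then adds to C2 of the new enone under a chiral bifunctional thiourea, which sets C2 as S. The step exploits the adjacent O1/C4a pair of ring A: C6 and C8 carry prenyl groups, so C4a is the only open site next to O1.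

Key step: step 7

Assumption: prenyl means 3-methylbut-2-en-1-yl and flavanone numbering (O1, C2–C4, C4a, C5–C8, C8a) is used throughout; the quinidine-derived pseudoenantiomer of the catalyst is taken as the one that gives 2S, and the quinine-derived one takes its place if the sense of induction is the opposite.

Step 1
Reactants: 1 1,3-bis(methoxymethoxy)benzene; 2 prenyl bromide
Product: 4 1,3-bis(methoxymethoxy)-2-prenylbenzene, via 2-lithio arene 3 (not isolated)
Conditions: n-BuLi, TMEDA, THF, 0 °C to rt; 2, −78 °C to rt
Reagents that add atoms: none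
Why: Directed ortho-metalation, in which the two OMOM groups cooperate and place lithium on the carbon between them (3), followed by SN2 alkylation of the aryllithium at the primary carbon of 2.

Step 2
Reactants: 4 1,3-bis(methoxymethoxy)-2-prenylbenzene; 2 prenyl bromide
Product: 6 1,3-bis(methoxymethoxy)-2,4-diprenylbenzene, via 4-lithio arene 5 (not isolated)
Conditions: n-BuLi, TMEDA, THF, 0 °C to rt; 2, −78 °C to rt
Reagents that add atoms: none
Why: Second directed ortho-metalation; C4 and C6 of 4 are equivalent and each lies ortho to one OMOM group, so the complex-induced proximity effect should favour ring lithiation (5) over removal of a benzylic–allylic proton, and SN2 alkylation by 2 follows as before.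

Step 3
Reactants: 6 1,3-bis(methoxymethoxy)-2,4-diprenylbenzene
Product: 8 1-iodo-2,4-bis(methoxymethoxy)-3,5-diprenylbenzene, via 6-lithio arene 7 (not isolated)
Conditions: n-BuLi, TMEDA, THF, −20 to 0 °C; I2, −78 °C; aq Na2S2O3 work-up
Reagents that add atoms: iodine, II
Why: Third directed ortho-metalation at the only ring C–H still ortho to an OMOM group (7), then iodination of the carbanion, which at −78 °C should be far faster than any reaction of iodine at the prenyl double bonds.

Step 4
Reactants: 8 1-iodo-2,4-bis(methoxymethoxy)-3,5-diprenylbenzene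
Product: 9 4-iodo-2,6-diprenylbenzene-1,3-diol
Conditions: TsOH·H2O (20 mol %), MeOH, 40 °C
Reagents that add atoms: none
Why: Acid-catalysed transacetalisation of both aryl MOM ethers to methanol; mild acid with a non-nucleophilic counter-ion and gentle warming should free the prenylated phenols without chroman closure or loss of iodine.

Step 5
Reactants: 9 4-iodo-2,6-diprenylbenzene-1,3-diol; 10 (E)-3,4-dimethoxycinnamoyl chloride
Product: 12 3-hydroxy-6-iodo-2,4-diprenylphenyl (E)-3,4-dimethoxycinnamate, via sodium phenoxide 11 (not isolated)
Conditions: NaH (1.0 equiv), THF, 0 °C; 10 (1.0 equiv), −40 °C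
Reagents that add atoms: none
Why: O-acylation of a phenoxide (Schotten–Baumann type); one equivalent of base should rest on the more acidic, iodine-flanked hydroxyl (11), which is acylated, while the less acidic hydroxyl between the two prenyl groups stays protonated.

Step 6
Reactants: 12 3-hydroxy-6-iodo-2,4-diprenylphenyl (E)-3,4-dimethoxycinnamate
Product: 13 3-(tert-butyldimethylsilyloxy)-6-iodo-2,4-diprenylphenyl (E)-3,4-dimethoxycinnamate
Conditions: TBSOTf, 2,6-lutidine, CH2Cl2, 0 °C to rt
Reagents that add atoms: TBSOTf (tert-butyldimethylsilyl trifluoromethanesulfonate), CC(C)(C)[Si](C)(C)OS(=O)(=O)C(F)(F)F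
Why: Silylation of the remaining hindered phenol by a strong silylating agent with a non-nucleophilic base; ester, iodide and alkenes are inert, and the silyl ether masks the acidic 7-OH that would otherwise consume the organolithium and tie up the amine catalyst in step 7.

Step 7
Reactants: 13 3-(tert-butyldimethylsilyloxy)-6-iodo-2,4-diprenylphenyl (E)-3,4-dimethoxycinnamate
Product: 17 (2S)-7-(tert-butyldimethylsilyloxy)-3',4'-dimethoxy-6,8-diprenylflavanone, via aryllithium 14 (not isolated), via lithium phenoxide 15 (not isolated), via 2'-hydroxychalcone 16 (not isolated)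
Conditions: n-BuLi (1.05 equiv), toluene/Et2O 3:1, −90 °C; AcOH (1.05 equiv), −78 °C; quinidine-derived 3,5-(CF3)2C6H3 thiourea (20 mol %), toluene, −20 °C to rt
Reagents that add atoms: none
Why: Iodine–lithium exchange at C4a is faster than addition of n-BuLi to the ester, and aryllithium 14 attacks the carbonyl carbon held next to it on O1 and collapses to lithium phenoxide 15, a 1,3 O-to-C acyl shift that makes C4–C4a (closest known type: anionic Fries rearrangement of o-haloaryl esters induced by halogen–metal exchange). 15 does not close by itself, because the ketone enolate that would result is much less stable than the phenoxide, so no racemic closure should run before AcOH sets free 16 and the catalyst is present. The catalyst binds the C4 carbonyl through its thiourea N–H bonds and takes the O1 proton with its quinuclidine nitrogen, and O1 adds to C2 in a 6-endo-trig intramolecular oxa-Michael addition that closes ring C (closest known type: organocatalytic enantioselective cyclisation of 2'-hydroxychalcones to flavanones). C2 is the only new stereocentre and is controlled by the catalyst, which should open the Si face of C2 to O1 and so give the S configuration. The step needs the acyl carbon to go to C4a and the oxygen to C2 (not the reverse, 4-arylcoumarin-type union): this is secured by the O1 tether, by the Z conformation of the ester, which holds C2 out of reach of the carbanion, by the prenyl groups that block C6 and C8, and by the silyl ether that masks the acidic 7-OH. Since the closure is reversible, it should be run cold and stopped once 16 is consumed, so that kinetic control is kept.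

Step 8
Reactants: 17 (2S)-7-(tert-butyldimethylsilyloxy)-3',4'-dimethoxy-6,8-diprenylflavanone
Product: 18 IN0946 [(2S)-7-hydroxy-3',4'-dimethoxy-6,8-diprenylflavanone]
Conditions: TBAF, AcOH (1:1), THF, 0 °C
Reagents that add atoms: none
Why: Fluoride-induced cleavage of the aryl silyl ether, whose phenoxide para to the ketone is a good leaving group; the AcOH buffer keeps the medium near neutral, so C2 should not be scrambled by retro-oxa-Michael opening and the prenyl groups are not protonated.

Compound list
1 | 1,3-bis(methoxymethoxy)benzene | COCOc1cccc(OCOC)c1 | starting material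
2 | prenyl bromide (1-bromo-3-methylbut-2-ene) | CC(C)=CCBr | starting material
3 | 2-lithio-1,3-bis(methoxymethoxy)benzene | COCOc1cccc(OCOC)c1[Li] | intermediate
4 | 1,3-bis(methoxymethoxy)-2-prenylbenzene | COCOc1cccc(OCOC)c1CC=C(C)C | intermediate
5 | 4-lithio-1,3-bis(methoxymethoxy)-2-prenylbenzene | COCOc1ccc([Li])c(OCOC)c1CC=C(C)C | intermediate
6 | 1,3-bis(methoxymethoxy)-2,4-diprenylbenzene | COCOc1ccc(CC=C(C)C)c(OCOC)c1CC=C(C)C | intermediate
7 | 6-lithio-1,3-bis(methoxymethoxy)-2,4-diprenylbenzene | COCOc1c([Li])cc(CC=C(C)C)c(OCOC)c1CC=C(C)C | intermediate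
8 | 1-iodo-2,4-bis(methoxymethoxy)-3,5-diprenylbenzene | COCOc1c(I)cc(CC=C(C)C)c(OCOC)c1CC=C(C)C | intermediate
9 | 4-iodo-2,6-diprenylbenzene-1,3-diol | Oc1c(I)cc(CC=C(C)C)c(O)c1CC=C(C)C | intermediate
10 | (E)-3,4-dimethoxycinnamoyl chloride | COc1ccc(/C=C/C(=O)Cl)cc1OC | starting material
11 | sodium 3-hydroxy-6-iodo-2,4-diprenylphenoxide | [Na+].[O-]c1c(I)cc(CC=C(C)C)c(O)c1CC=C(C)C | intermediate
12 | 3-hydroxy-6-iodo-2,4-diprenylphenyl (E)-3,4-dimethoxycinnamate | COc1ccc(/C=C/C(=O)Oc2c(I)cc(CC=C(C)C)c(O)c2CC=C(C)C)cc1OC | intermediate
13 | 3-(tert-butyldimethylsilyloxy)-6-iodo-2,4-diprenylphenyl (E)-3,4-dimethoxycinnamate | COc1ccc(/C=C/C(=O)Oc2c(I)cc(CC=C(C)C)c(O[Si](C)(C)C(C)(C)C)c2CC=C(C)C)cc1OC | intermediate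
14 | 3-(tert-butyldimethylsilyloxy)-6-lithio-2,4-diprenylphenyl (E)-3,4-dimethoxycinnamate | COc1ccc(/C=C/C(=O)Oc2c([Li])cc(CC=C(C)C)c(O[Si](C)(C)C(C)(C)C)c2CC=C(C)C)cc1OC | intermediate
15 | lithium 2'-phenoxide of chalcone 16 | [Li+].COc1ccc(/C=C/C(=O)c2cc(CC=C(C)C)c(O[Si](C)(C)C(C)(C)C)c(CC=C(C)C)c2[O-])cc1OC | intermediate
16 | (E)-1-[4-(tert-butyldimethylsilyloxy)-2-hydroxy-3,5-diprenylphenyl]-3-(3,4-dimethoxyphenyl)prop-2-en-1-one | COc1ccc(/C=C/C(=O)c2cc(CC=C(C)C)c(O[Si](C)(C)C(C)(C)C)c(CC=C(C)C)c2O)cc1OC | intermediate
17 | (2S)-7-(tert-butyldimethylsilyloxy)-3',4'-dimethoxy-6,8-diprenylflavanone | COc1ccc([C@@H]2CC(=O)c3cc(CC=C(C)C)c(O[Si](C)(C)C(C)(C)C)c(CC=C(C)C)c3O2)cc1OC | intermediate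
18 | IN0946, (2S)-7-hydroxy-3',4'-dimethoxy-6,8-diprenylflavanone | COc1ccc([C@@H]2CC(=O)c3cc(CC=C(C)C)c(O)c(CC=C(C)C)c3O2)cc1OC | target

Total step count: 8. Longest linear sequence: 8 steps (1 to 18).

Steps most likely to fail

**Step 7.** Ring closure of the electron-rich enone may be slow and reversible, so that retro-oxa-Michael opening erodes the enantiomeric purity. Lithium acetate may also compete for the hydrogen-bond donor of the catalyst. The fallback moves stereocontrol from the ring closure to a later catalytic resolution. Setting out from 13, the iodine–lithium exchange and acyl shift are run as before through 14, 15 and 16. The flask is then charged with NaOAc in EtOH and warmed, which should close ring C without stereocontrol and give the racemic silyl flavanone F1. F1 is resolved kinetically by asymmetric transfer hydrogenation [RuCl(p-cymene)(TsDPEN), HCO2H/Et3N], using the catalyst enantiomer that reduces the 2R ketone faster. This should convert that enantiomer into the cis-(2R,4R)-flavan-4-ol F2 and leave the 2S ketone. The 2S ketone is 17, where the route is rejoined after chromatography.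

**Step 5.** Discrimination between the two flanked hydroxyl groups may be poor, with acylation at the wrong oxygen or at both. The fallback protects first, differentiates by leaving-group ability and acylates last. Setting out from 9, both phenols are silylated (TBSOTf, 2,6-lutidine) to the bis-silyl ether F3. Brief treatment with catalytic K2CO3 in MeOH at low temperature should cleave first the silyl ether of the more acidic, iodine-flanked phenol and give the mono-silyl phenol F4. Its only free hydroxyl is then acylated by 10 (Et3N, DMAP, CH2Cl2) to give 13, where the route is rejoined.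

**Step 3.** n-BuLi may remove a benzylic–allylic proton of a prenyl group in competition with ring lithiation, so that the iodine ends up in side-chain products. The fallback uses no halogen handle and a homolytic instead of an anionic acyl shift.
- Setting out from 6, acid methanolysis of both MOM ethers gives 2,4-diprenylresorcinol F5.
- The hydroxyl with one free ortho position is much less hindered than the one between the prenyl groups. It should be acylated selectively by 10 (Et3N, CH2Cl2, −20 °C) to the mono-cinnamate F6.
- Silylation (TBSOTf, 2,6-lutidine) gives the silyl ether F7.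
- Irradiation (photo-Fries rearrangement, about 300 nm, degassed cyclohexane) should move the acyl group to the only free ortho carbon and give 16, where the route is rejoined.
- 16 is then closed by the thiourea catalyst as in step 7.

Further compounds
F1 | step 7 | racemic 7-(tert-butyldimethylsilyloxy)-3',4'-dimethoxy-6,8-diprenylflavanone | COc1ccc(C2CC(=O)c3cc(CC=C(C)C)c(O[Si](C)(C)C(C)(C)C)c(CC=C(C)C)c3O2)cc1OC
F2 | step 7 | (2R,4R)-7-(tert-butyldimethylsilyloxy)-3',4'-dimethoxy-6,8-diprenylflavan-4-ol (2,4-cis) | COc1ccc([C@H]2C[C@@H](O)c3cc(CC=C(C)C)c(O[Si](C)(C)C(C)(C)C)c(CC=C(C)C)c3O2)cc1OC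
F3 | step 5 | 1-iodo-2,4-bis(tert-butyldimethylsilyloxy)-3,5-diprenylbenzene | CC(C)(C)[Si](C)(C)Oc1c(I)cc(CC=C(C)C)c(O[Si](C)(C)C(C)(C)C)c1CC=C(C)C
F4 | step 5 | 3-(tert-butyldimethylsilyloxy)-6-iodo-2,4-diprenylphenol | Oc1c(I)cc(CC=C(C)C)c(O[Si](C)(C)C(C)(C)C)c1CC=C(C)C
F5 | step 3 | 2,4-diprenylbenzene-1,3-diol | Oc1ccc(CC=C(C)C)c(O)c1CC=C(C)C
F6 | step 3 | 3-hydroxy-2,4-diprenylphenyl (E)-3,4-dimethoxycinnamate | COc1ccc(/C=C/C(=O)Oc2ccc(CC=C(C)C)c(O)c2CC=C(C)C)cc1OC
F7 | step 3 | 3-(tert-butyldimethylsilyloxy)-2,4-diprenylphenyl (E)-3,4-dimethoxycinnamate | COc1ccc(/C=C/C(=O)Oc2ccc(CC=C(C)C)c(O[Si](C)(C)C(C)(C)C)c2CC=C(C)C)cc1OC
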